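The pyran ring is cut at both bonds that flank its C3=C4 alkene: C2–C3 at the gem-dimethyl carbon and C4–C4a at the ring A carbon lying between the oxygen-bearing carbons C5 and C8a. The key step exploits C2 being a tertiary carbon on the ring oxygen O1: a phenoxyisobutyric redox-active ester (the N-acyloxyphthalimide of 2-(3-bromo-5-hydroxyphenoxy)-2-methylpropanoic acid) releases a stabilised tertiary α-aryloxy radical that adds to phenyl vinyl sulfone (an acetylene equivalent), and the adduct radical closes onto electron-rich ring A, all in one photoredox operation. Sulfinate elimination then unveils the chromene; a Claisen rearrangement installs the prenyl group and a late B-alkyl Suzuki coupling attaches the 4-hydroxyphenethyl arm.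

Key step: step 3

Remark: chromene numbering is used throughout (O1, C2, C3, C4, C4a, C5 to C8, C8a); the benzo ring is ring A and the 4-hydroxyphenyl ring is ring B. The target has no stereocentre; the only stereocentre on the route (C4 of compound 6) is racemic and is removed in step 4.

Step 1
Reactants: 1 5-bromobenzene-1,3-diol; 2 2-bromo-2-methylpropanoic acid
Product: 3 2-(3-bromo-5-hydroxyphenoxy)-2-methylpropanoic acid
Conditions: 1 (3 equiv), NaOH (powder), butan-2-one, 50 °C; then aq HCl; excess 1 recovered
Reagents that add atoms: none
Why: Williamson-type O-alkylation of the phenoxide by the α-bromo carboxylate, the standard entry to aryloxyisobutyric acids, should stop at one hydroxyl because the diol is in excess.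

Step 2
Reactants: 3 2-(3-bromo-5-hydroxyphenoxy)-2-methylpropanoic acid
Product: 4 1,3-dioxoisoindolin-2-yl 2-(3-bromo-5-hydroxyphenoxy)-2-methylpropanoate
Conditions: N-hydroxyphthalimide, DIC, DMAP (cat.), CH2Cl2, 0 °C to rt
Reagents that add atoms: N-hydroxyphthalimide, O=C1c2ccccc2C(=O)N1O
Why: Steglich-type carbodiimide esterification, in which the acidic N-hydroxyphthalimide should outcompete the free phenol for the activated, hindered tertiary acid.

Step 3
Reactants: 4 1,3-dioxoisoindolin-2-yl 2-(3-bromo-5-hydroxyphenoxy)-2-methylpropanoate; 5 phenyl vinyl sulfone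
Product: 6 rac-7-bromo-2,2-dimethyl-4-(phenylsulfonyl)chroman-5-ol
Conditions: 5 (2.5 equiv), fac-Ir(ppy)3 (1 mol %), degassed MeCN, blue LEDs (450 nm), rt, no added base
Reagents that add atoms: none
Why: Photoexcited fac-Ir(ppy)3 reduces the N-acyloxyphthalimide, which loses CO2 and phthalimide anion to give the tertiary α-aryloxy radical at C2; this nucleophilic radical adds to the CH2 terminus of the vinyl sulfone (Giese addition, C2–C3 bond), the electrophilic α-sulfonyl radical at C4 then attacks ring A (C4–C4a bond), and the cyclohexadienyl radical is oxidised by the tetravalent iridium species and deprotonated by phthalimide anion, so the cycle needs no external oxidant or reductant. The closest known reaction type is the photoredox radical (4+2) annulation of redox-active esters of α-aryloxy acids with electron-poor alkenes to chromans. The pyran ring closes in a six-membered ortho homolytic aromatic substitution (6-exo-trig with respect to the C4a–C5 π bond). The new stereocentre C4 is formed without control, as a racemate, and is destroyed in step 4. The step needs ring closure at C4a (between C5 and C8a) and not at C8: the free C5 hydroxyl can hydrogen-bond to a sulfonyl oxygen and guide the radical to its own ortho carbon, while the bromine at C7 deactivates and shields C8 towards the electrophilic radical. It also needs cyclisation to outrun reduction of the α-sulfonyl radical, which the oxidative quenching cycle, with no stoichiometric reductant present, should secure.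

Step 4
Reactants: 6 rac-7-bromo-2,2-dimethyl-4-(phenylsulfonyl)chroman-5-ol
Product: 7 7-bromo-2,2-dimethyl-2H-chromen-5-ol
Conditions: t-BuOK (3 equiv), THF, 0 °C to rt; aq NH4Cl
Reagents that add atoms: none
Why: Base-induced β-elimination of benzenesulfinate from the benzylic sulfone (E1cB-like, assisted by the ortho phenoxide) should give the conjugated C3=C4 alkene, completing the use of the vinyl sulfone as an acetylene equivalent.

Step 5
Reactants: 8 2-methylbut-3-en-2-ol
Product: 10 tert-butyl (2-methylbut-3-en-2-yl) carbonate, via lithium alkoxide 9 (not isolated)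
Conditions: n-BuLi, THF, −78 to 0 °C; then Boc2O, 0 °C to rt
Reagents that add atoms: di-tert-butyl dicarbonate, CC(C)(C)OC(=O)OC(=O)OC(C)(C)C
Why: O-acylation of the tertiary lithium alkoxide with Boc2O is the standard preparation of this allylic carbonate.

Step 6
Reactants: 7 7-bromo-2,2-dimethyl-2H-chromen-5-ol; 10 tert-butyl (2-methylbut-3-en-2-yl) carbonate
Product: 11 7-bromo-2,2-dimethyl-5-[(2-methylbut-3-en-2-yl)oxy]-2H-chromene
Conditions: 10 (1.5 equiv), Pd(PPh3)4 (3 mol %), THF, 0 °C
Reagents that add atoms: none
Why: Tsuji–Trost O-allylation, in which decarboxylative ionisation gives a 1,1-dimethylallyl palladium species that the phenoxide attacks kinetically at its substituted terminus to give the tertiary ether, while at 0 °C zerovalent palladium should not insert into the electron-rich aryl bromide.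

Step 7
Reactants: 11 7-bromo-2,2-dimethyl-5-[(2-methylbut-3-en-2-yl)oxy]-2H-chromene
Product: 12 7-bromo-2,2-dimethyl-6-(3-methylbut-2-en-1-yl)-2H-chromen-5-ol
Conditions: Eu(fod)3 (10 mol %), CHCl3, 60 °C
Reagents that add atoms: none
Why: Aromatic Claisen rearrangement ([3,3]) should deliver the allyl unit, with inversion to the prenyl group, to C6, the only unsubstituted ortho carbon because C4a is blocked by the pyran ring, and tautomerisation restores the phenol.

Step 8
Reactants: 13 4-vinylphenyl acetate; 12 7-bromo-2,2-dimethyl-6-(3-methylbut-2-en-1-yl)-2H-chromen-5-ol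
Product: 16 7-[2-(4-hydroxyphenyl)ethyl]-2,2-dimethyl-6-(3-methylbut-2-en-1-yl)-2H-chromen-5-ol, via alkylborane 14 (not isolated), via aryl acetate 15 (not isolated)
Conditions: 13 (1.6 equiv), 9-BBN (1.5 equiv), THF, 0 °C to rt; then 12, Pd(OAc)2 (5 mol %), SPhos (10 mol %), aq K3PO4, THF, 60 °C; then NaOH, MeOH, rt; aq NH4Cl
Reagents that add atoms: none
Why: Anti-Markovnikov hydroboration of the styrene followed by B-alkyl Suzuki–Miyaura coupling should join the two rings through the CH2CH2 bridge without touching the prenyl and chromene alkenes (the styrene is in excess, so no B–H remains), and the basic medium cleaves the aryl acetate in the same pot.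

Compound list
1 | 5-bromobenzene-1,3-diol | Oc1cc(O)cc(Br)c1 | starting material
2 | 2-bromo-2-methylpropanoic acid | CC(C)(Br)C(=O)O | starting material
3 | 2-(3-bromo-5-hydroxyphenoxy)-2-methylpropanoic acid | CC(C)(Oc1cc(O)cc(Br)c1)C(=O)O | intermediate
4 | 1,3-dioxoisoindolin-2-yl 2-(3-bromo-5-hydroxyphenoxy)-2-methylpropanoate | CC(C)(Oc1cc(O)cc(Br)c1)C(=O)ON1C(=O)c2ccccc2C1=O | intermediate
5 | phenyl vinyl sulfone | C=CS(=O)(=O)c1ccccc1 | starting material
6 | rac-7-bromo-2,2-dimethyl-4-(phenylsulfonyl)chroman-5-ol (racemate) | CC1(C)CC(S(=O)(=O)c2ccccc2)c2c(O)cc(Br)cc2O1 | intermediate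
7 | 7-bromo-2,2-dimethyl-2H-chromen-5-ol | CC1(C)C=Cc2c(O)cc(Br)cc2O1 | intermediate
8 | 2-methylbut-3-en-2-ol | C=CC(C)(C)O | starting material
9 | lithium 2-methylbut-3-en-2-olate | [Li+].[O-]C(C)(C)C=C | intermediate (not isolated)
10 | tert-butyl (2-methylbut-3-en-2-yl) carbonate | C=CC(C)(C)OC(=O)OC(C)(C)C | intermediate
11 | 7-bromo-2,2-dimethyl-5-[(2-methylbut-3-en-2-yl)oxy]-2H-chromene | C=CC(C)(C)Oc1cc(Br)cc2c1C=CC(C)(C)O2 | intermediate
12 | 7-bromo-2,2-dimethyl-6-(3-methylbut-2-en-1-yl)-2H-chromen-5-ol | CC(C)=CCc1c(Br)cc2c(c1O)C=CC(C)(C)O2 | intermediate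
13 | 4-vinylphenyl acetate (4-acetoxystyrene) | C=Cc1ccc(OC(C)=O)cc1 | starting material
14 | 9-[2-(4-acetoxyphenyl)ethyl]-9-borabicyclo[3.3.1]nonane | CC(=O)Oc1ccc(CCB2C3CCCC2CCC3)cc1 | intermediate (not isolated)
15 | 4-{2-[5-hydroxy-2,2-dimethyl-6-(3-methylbut-2-en-1-yl)-2H-chromen-7-yl]ethyl}phenyl acetate | CC(C)=CCc1c(CCc2ccc(OC(C)=O)cc2)cc2c(c1O)C=CC(C)(C)O2 | intermediate (not isolated)
16 | 7-[2-(4-hydroxyphenyl)ethyl]-2,2-dimethyl-6-(3-methylbut-2-en-1-yl)-2H-chromen-5-ol | CC(C)=CCc1c(CCc2ccc(O)cc2)cc2c(c1O)C=CC(C)(C)O2 | target

Total step count: 8. Longest linear sequence: 7 (steps 1, 2, 3, 4, 6, 7, 8); step 5 prepares a reagent on a side branch.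

Steps most likely to fail

Step 3 (key step). The ring closure may take place at the wrong ortho carbon (C8 instead of C4a), or the adduct radical may be reduced or pick up a hydrogen atom before it cyclises, leaving an open-chain Giese adduct. The fallback sets out from compound 1 and comes back at compound 7, replacing steps 1 to 4. Compound 1 is condensed with 3-methylbut-2-enal (ethylenediammonium diacetate cat., toluene, reflux). Knoevenagel-type condensation at the carbon between the two hydroxyls should give the ortho-quinone methide F1, which closes by oxa-6π electrocyclisation to 7. Either hydroxyl of the symmetric diol leads to the same product. This fallback closes the pyran ring through O1–C2 instead of C2–C3.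

Step 8. Oxidative addition at the aryl bromide, which is flanked by the prenyl group and sits on a phenoxide-bearing ring, may be slow, so that β-hydride elimination and protodeboronation consume the alkylborane. The fallback sets out from compound 12 and comes back at compound 15, with the roles of the coupling partners reversed. Suzuki–Miyaura vinylation of 12 with potassium vinyltrifluoroborate (PdCl2(dppf), Cs2CO3, THF/H2O, 70 °C) should give the 7-vinyl chromenol F2. 9-BBN (2.2 equiv, one of which is taken up by the phenol) should hydroborate only the monosubstituted vinyl group, giving the alkylborane F3. Coupling of F3 with 4-iodophenyl acetate (PdCl2(dppf), aq NaOH, THF, 60 °C) gives 15, which is saponified in the same basic medium to 16.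

Step 7. The tertiary allyl ether may ionise instead of rearranging in a concerted way, which would lead to loss of the allyl group or migration to the para carbon C8; the concerted shift into the position next to bromine is also sterically slowed. The fallback sets out from compound 7 and comes back at compound 12, replacing steps 5 to 7. O-alkylation of 7 with 1-bromo-3-methylbut-2-ene (K2CO3, acetone, rt) gives the prenyl ether F4. A clay-promoted [1,3] shift (montmorillonite K10, CH2Cl2, 0 °C) then moves the prenyl group from oxygen to the free ortho carbon C6, giving 12.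

Further compounds
F1 | step 3 | 3-bromo-5-hydroxy-6-(3-methylbut-2-en-1-ylidene)cyclohexa-2,4-dien-1-one (ortho-quinone methide) | CC(C)=CC=C1C(=O)C=C(Br)C=C1O
F2 | step 8 | 2,2-dimethyl-6-(3-methylbut-2-en-1-yl)-7-vinyl-2H-chromen-5-ol | CC(C)=CCc1c(C=C)cc2c(c1O)C=CC(C)(C)O2
F3 | step 8 | 7-[2-(9-borabicyclo[3.3.1]nonan-9-yl)ethyl]-2,2-dimethyl-6-(3-methylbut-2-en-1-yl)-2H-chromen-5-ol (phenol drawn free) | CC(C)=CCc1c(CCB3C4CCCC3CCC4)cc2c(c1O)C=CC(C)(C)O2
F4 | step 7 | 7-bromo-2,2-dimethyl-5-[(3-methylbut-2-en-1-yl)oxy]-2H-chromene | CC(C)=CCOc1cc(Br)cc2c1C=CC(C)(C)O2
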